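**Retrosynthetic overview**

1. Locants follow the decalin numbering of the target: C1 ketone, C2 methyl carbinol, C3 (sec-butyl), C4 (quaternary), C4a and C8a (ring fusion), C5 (methyl), C7 (diol carbon); ring A = C1–C2–C3–C4–C4a–C8a, ring B = C4a–C5–C6–C7–C8–C8a.
2. End game: the cis ring fusion comes last, by hydroxyl-directed hydrogenation of a C4a=C8a enone; before that the C7 diol is made from an exocyclic alkene, the 3-hydroxypropanoyl chain from a C4 nitrile (MeLi, then formaldehyde aldol) and the C4 methyl group by methylation of the nitrile anion.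
3. Key disconnection: ring A is opened at C1–C8a and C2–C3, which takes out C1(=O)–C2(OH)CH3 as a lactic acid unit (a 2-tert-butyl-5-methyl-1,3-dioxolan-4-one, nucleophilic at C2 and electrophilic at C1) and leaves a 2-(cyclohexenyl)alk-2-enenitrile.
4. Enabling feature: the α-hydroxy ketone C1/C2 of ring A sits between C3 and C8a; with C4 carried as a nitrile-bearing sp2 carbon and C4a=C8a as an alkene, C3 is the β-carbon of an unsaturated nitrile and C8a the far end of the allyl anion (C4–C4a–C8a) that conjugate addition creates, so Michael addition at C3 and Claisen acylation at C8a close ring A.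
5. Ring order: ring B is bought as 4-methylidenecyclohexanone (C5 methyl by hydrazone alkylation), ring A is built onto it in the key step, and the sec-butyl stereocentre comes from (R)-2-methylbutanoic acid.

Key step: step 11

Remark: stereocentres that are erased or reset later (the two aldol centres of the step 8 product, C4 before step 13, C1 between steps 12 and 15) are carried as mixtures of epimers and are left open in the SMILES.

**Route**

Step 1
Reactants: 1 4-methylidenecyclohexan-1-one
Product: 2 (2S)-2-(methoxymethyl)-N-(4-methylidenecyclohexylidene)pyrrolidin-1-amine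
Conditions: SAMP (1.05 equiv), neat, 60 °C
Reagents that add atoms: (2S)-1-amino-2-(methoxymethyl)pyrrolidine (SAMP), COC[C@@H]1CCCN1N
Why: Hydrazone formation from a ketone and a 1,1-disubstituted hydrazine is reliable and attaches the chiral auxiliary for the next step; no stereocentre is formed.

Step 2
Reactants: 2 (2S)-2-(methoxymethyl)-N-(4-methylidenecyclohexylidene)pyrrolidin-1-amine
Product: 4 (2S)-2-(methoxymethyl)-N-[(2R)-2-methyl-4-methylidenecyclohexylidene]pyrrolidin-1-amine, via lithium azaenolate 3 (not isolated)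
Conditions: LiN(iPr)2, THF, 0 °C; MeI, −95 °C to 23 °C
Reagents that add atoms: iodomethane, CI
Why: Azaenolate alkylation by the SAMP hydrazone method, in which the chelated lithium azaenolate should be methylated on the face away from the methoxymethyl arm, is expected to set the (R)-configured methyl-bearing carbon (C5 of the target), the two α-positions being equivalent.

Step 3
Reactants: 4 (2S)-2-(methoxymethyl)-N-[(2R)-2-methyl-4-methylidenecyclohexylidene]pyrrolidin-1-amine
Product: 5 (2R)-2-methyl-4-methylidenecyclohexan-1-one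
Conditions: sat. aq. oxalic acid, Et2O, 23 °C
Reagents that add atoms: water, O
Why: Two-phase hydrazone hydrolysis with oxalic acid should regenerate the ketone without epimerising the α-stereocentre or moving the exocyclic alkene.

Step 4
Reactants: 5 (2R)-2-methyl-4-methylidenecyclohexan-1-one
Product: 7 (6R)-6-methyl-4-methylidenecyclohex-1-en-1-yl trifluoromethanesulfonate, via lithium enolate 6 (not isolated)
Conditions: LiN(iPr)2, THF, −78 °C; PhNTf2, −78 to 0 °C
Reagents that add atoms: N-phenylbis(trifluoromethanesulfonimide), O=S(=O)(N(c1ccccc1)S(=O)(=O)C(F)(F)F)C(F)(F)F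
Why: Kinetic deprotonation at the less substituted α-carbon followed by O-triflation (enol triflate formation) places the ring alkene at the future C4a=C8a position and removes the ketone before the α-stereocentre can epimerise.

Step 5
Reactants: 7 (6R)-6-methyl-4-methylidenecyclohex-1-en-1-yl trifluoromethanesulfonate
Product: 8 2-[(6R)-6-methyl-4-methylidenecyclohex-1-en-1-yl]acetonitrile
Conditions: BrZnCH2CN (from BrCH2CN and Zn dust, THF), Pd2(dba)3 (cat.), XPhos, THF, 50 °C
Reagents that add atoms: (cyanomethyl)zinc bromide, N#CC[Zn]Br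
Why: Negishi cross-coupling of the alkenyl triflate with the Reformatsky-type zinc reagent of bromoacetonitrile should join the future C4 (with the nitrile as masked acyl group) to C4a without moving the alkene; no stereocentre is formed.

Step 6
Reactants: 9 (2R)-2-methylbutanoic acid
Product: 10 (2R)-2-methylbutan-1-ol
Conditions: LiAlH4, Et2O, 0 to 23 °C; H2O
Reagents that add atoms: none
Why: Hydride reduction of a carboxylic acid to the primary alcohol does not touch the α-stereocentre.

Step 7
Reactants: 10 (2R)-2-methylbutan-1-ol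
Product: 11 (2R)-2-methylbutanal
Conditions: TEMPO (cat.), PhI(OAc)2, CH2Cl2, 23 °C; solution used at once
Reagents that add atoms: none
Why: Oxoammonium-mediated (TEMPO) oxidation stops at the aldehyde under non-basic conditions, so the labile α-stereocentre should survive.

Step 8
Reactants: 8 2-[(6R)-6-methyl-4-methylidenecyclohex-1-en-1-yl]acetonitrile + 11 (2R)-2-methylbutanal
Product: 13 (4R)-3-hydroxy-4-methyl-2-[(6R)-6-methyl-4-methylidenecyclohex-1-en-1-yl]hexanenitrile (C2/C3 epimers), via lithiated nitrile 12 (not isolated)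
Conditions: LiN(iPr)2, THF, −78 °C; 11; AcOH
Reagents that add atoms: none
Why: Aldol-type addition of the α-lithiated allylic nitrile to the aldehyde takes place at the α-carbon and forms the future C3–C4 bond; the two new centres are left uncontrolled because step 9 destroys both.

Step 9
Reactants: 13 (4R)-3-hydroxy-4-methyl-2-[(6R)-6-methyl-4-methylidenecyclohex-1-en-1-yl]hexanenitrile
Product: 15 (2Z,4R)-4-methyl-2-[(6R)-6-methyl-4-methylidenecyclohex-1-en-1-yl]hex-2-enenitrile, via methanesulfonate 14 (not isolated)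
Conditions: MsCl, Et3N, CH2Cl2, 0 °C; DBU, 23 °C
Reagents that add atoms: none
Why: Mesylation and base-induced E1cB elimination should give the conjugated dienyl nitrile with the sec-butyl group cis to the small cyano group (Z) for steric reasons; no new stereocentre remains.

Step 10
Reactants: 16 (2R)-2-hydroxypropanoic acid
Product: 17 (2R,5R)-2-tert-butyl-5-methyl-1,3-dioxolan-4-one
Conditions: tBuCHO, TsOH (cat.), pentane, reflux with water separator; crystallisation of the cis isomer
Reagents that add atoms: 2,2-dimethylpropanal (pivalaldehyde), CC(C)(C)C=O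
Why: Acid-catalysed acetalisation of the α-hydroxy acid gives the cis-dioxolanone, whose acetal carbon stores the chirality of the lactic acid carbon for the key step (self-regeneration of a stereocentre).

Step 11
Reactants: 15 (2Z,4R)-4-methyl-2-[(6R)-6-methyl-4-methylidenecyclohex-1-en-1-yl]hex-2-enenitrile + 17 (2R,5R)-2-tert-butyl-5-methyl-1,3-dioxolan-4-one
Product: 21 (2S,3R,5R)-3-[(2R)-butan-2-yl]-2-hydroxy-2,5-dimethyl-7-methylidene-1-oxo-1,2,3,4,5,6,7,8-octahydronaphthalene-4-carbonitrile (C4 epimers), via lithium dioxolanone enolate 18 (not isolated), via lithiated Michael adduct 19 (not isolated), via lithium hemiketal alkoxide 20 (not isolated)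
Conditions: LiN(iPr)2 (1.1 equiv), THF, −78 °C; 15, DMPU, −78 to −30 °C; AcOH; Et3N, CH2Cl2, 23 °C
Reagents that add atoms: none
Why: Proposed new method: enolate 18 should add in a Michael sense to C3 of the unsaturated nitrile 15, and the resulting nitrile-stabilised allyl anion 19, whose charge is shared by C4 and C8a, should attack the lactone carbonyl through C8a to give hemiketal alkoxide 20, which collapses to the ketone with loss of pivalaldehyde; the closest known reaction type is the Michael–Claisen (Michael–Dieckmann) annulation, used here in vinylogous form with the dioxolanone as a bifunctional lactic acid unit. Ring A closes by a 6-exo-trig attack of C8a on the carbonyl after the intermolecular conjugate addition, so C2–C3 and C1–C8a form in one flask operation. C2 is controlled by the tert-butyl acetal, the acceptor entering trans to it (net retention of the lactic acid configuration); C3 should follow from approach of the acceptor with its sec-butyl group turned away from the dioxolanone ring, reinforced because the conjugate addition is reversible and the adduct with the sec-butyl group on the exo face of the forming bicycle should cyclise faster. C4 is formed as a mixture and is set in step 13, and C8a becomes sp2 again when the acidic product is equilibrated to the conjugated enone with Et3N. The step needs conjugate addition instead of γ-deprotonation of 15, and acylation at C8a instead of C4; the nitrile (no 1,2-addition), the low temperature and the four-membered ring that attack through C4 would require should secure both.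

Step 12
Reactants: 21 (2S,3R,5R)-3-[(2R)-butan-2-yl]-2-hydroxy-2,5-dimethyl-7-methylidene-1-oxo-1,2,3,4,5,6,7,8-octahydronaphthalene-4-carbonitrile
Product: 22 (2S,3R,5R)-3-[(2R)-butan-2-yl]-1,2-dihydroxy-2,5-dimethyl-7-methylidene-1,2,3,4,5,6,7,8-octahydronaphthalene-4-carbonitrile (C1/C4 epimers)
Conditions: NaBH4, CeCl3·7H2O, MeOH, −40 °C
Reagents that add atoms: none
Why: Luche 1,2-reduction turns the enone into an allylic alcohol so that the anion of the next step cannot be alkylated at C8a as a vinylogous keto-nitrile; the new C1 centre is uncontrolled and is removed in step 15.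

Step 13
Reactants: 22 (2S,3R,5R)-3-[(2R)-butan-2-yl]-1,2-dihydroxy-2,5-dimethyl-7-methylidene-1,2,3,4,5,6,7,8-octahydronaphthalene-4-carbonitrile
Product: 24 (2S,3R,4S,5R)-3-[(2R)-butan-2-yl]-1,2-dihydroxy-2,4,5-trimethyl-7-methylidene-1,2,3,4,5,6,7,8-octahydronaphthalene-4-carbonitrile (C1 epimers), via trilithium salt 23 (not isolated)
Conditions: LiN(iPr)2 (3.3 equiv), THF, DMPU, −78 °C; MeI (1.1 equiv); AcOH
Reagents that add atoms: iodomethane, CI
Why: Alkylation of the nitrile-stabilised allylic anion occurs at its α-carbon, and iodomethane should approach the flat anion from the face opposite the neighbouring sec-butyl group and the pseudoaxial C5 methyl group, which sets the quaternary C4 centre (methyl β, nitrile α) and keeps the C4a=C8a alkene.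

Step 14
Reactants: 24 (2S,3R,4S,5R)-3-[(2R)-butan-2-yl]-1,2-dihydroxy-2,4,5-trimethyl-7-methylidene-1,2,3,4,5,6,7,8-octahydronaphthalene-4-carbonitrile
Product: 26 (2S,3R,4S,5R)-4-acetyl-3-[(2R)-butan-2-yl]-2,4,5-trimethyl-7-methylidene-1,2,3,4,5,6,7,8-octahydronaphthalene-1,2-diol (C1 epimers), via lithium ketimide 25 (not isolated)
Conditions: MeLi (5 equiv), Et2O/THF, 0 to 23 °C; aq. HCl (pH 3), 0 °C
Reagents that add atoms: methyllithium, [Li]C; water, O
Why: Addition of methyllithium to the nitrile stops at the metallo-imine, whose mild hydrolysis gives the methyl ketone (ketone synthesis from a nitrile), the two hydroxyls being protected as alkoxides; no stereocentre is formed.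

Step 15
Reactants: 26 (2S,3R,4S,5R)-4-acetyl-3-[(2R)-butan-2-yl]-2,4,5-trimethyl-7-methylidene-1,2,3,4,5,6,7,8-octahydronaphthalene-1,2-diol
Product: 27 (2S,3R,4S,5R)-4-acetyl-3-[(2R)-butan-2-yl]-2-hydroxy-2,4,5-trimethyl-7-methylidene-3,4,5,6,7,8-hexahydronaphthalen-1(2H)-one
Conditions: (nPr4N)RuO4 (cat.), NMO, 4 Å molecular sieves, CH2Cl2, 23 °C
Reagents that add atoms: none
Why: Ley–Griffith oxidation should convert the secondary allylic alcohol into the enone and leave the tertiary alcohol alone, which also removes the uncontrolled C1 centre.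

Step 16
Reactants: 27 (2S,3R,4S,5R)-4-acetyl-3-[(2R)-butan-2-yl]-2-hydroxy-2,4,5-trimethyl-7-methylidene-3,4,5,6,7,8-hexahydronaphthalen-1(2H)-one
Product: 29 (2S,3R,4S,5R)-3-[(2R)-butan-2-yl]-2-hydroxy-4-(3-hydroxypropanoyl)-2,4,5-trimethyl-7-methylidene-3,4,5,6,7,8-hexahydronaphthalen-1(2H)-one, via dilithium enolate 28 (not isolated)
Conditions: LiN(iPr)2 (2.2 equiv), THF, −78 °C; CH2O (gas, from paraformaldehyde), −78 °C; AcOH
Reagents that add atoms: formaldehyde, C=O
Why: Kinetic deprotonation of the methyl ketone (its other α-carbon is quaternary and the enone has no α'-hydrogen) and aldol addition to monomeric formaldehyde should give the β-hydroxy ketone side chain; no stereocentre is formed.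

Step 17
Reactants: 29 (2S,3R,4S,5R)-3-[(2R)-butan-2-yl]-2-hydroxy-4-(3-hydroxypropanoyl)-2,4,5-trimethyl-7-methylidene-3,4,5,6,7,8-hexahydronaphthalen-1(2H)-one
Product: 30 (2S,3R,4S,5R,7R)-3-[(2R)-butan-2-yl]-2,7-dihydroxy-7-(hydroxymethyl)-4-(3-hydroxypropanoyl)-2,4,5-trimethyl-3,4,5,6,7,8-hexahydronaphthalen-1(2H)-one
Conditions: OsO4 (cat.), NMO, acetone/H2O, 0 to 23 °C
Reagents that add atoms: N-methylmorpholine N-oxide, C[N+]1([O-])CCOCC1; water, O
Why: Catalytic OsO4 dihydroxylation should attack only the electron-rich 1,1-disubstituted alkene, from the equatorial direction opposite the pseudoaxial C5 methyl group, which places the tertiary hydroxyl β and the hydroxymethyl group α at C7.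

Step 18
Reactants: 30 (2S,3R,4S,5R,7R)-3-[(2R)-butan-2-yl]-2,7-dihydroxy-7-(hydroxymethyl)-4-(3-hydroxypropanoyl)-2,4,5-trimethyl-3,4,5,6,7,8-hexahydronaphthalen-1(2H)-one
Product: 31 (2S,3R,4R,4aR,5R,7R,8aS)-3-[(2R)-butan-2-yl]-2,7-dihydroxy-7-(hydroxymethyl)-4-(3-hydroxypropanoyl)-2,4,5-trimethyloctahydronaphthalen-1(2H)-one
Conditions: H2 (4 bar), [Ir(cod)(PCy3)(py)]PF6 (cat.), CH2Cl2, 23 °C
Reagents that add atoms: none
Why: Hydroxyl-directed homogeneous hydrogenation, in which the cationic iridium catalyst bound to the β-oriented C2 and C7 hydroxyls should deliver both hydrogens to the β-face of the tetrasubstituted C4a=C8a alkene, sets the cis ring fusion (C4a and C8a) in one syn addition under neutral conditions that do not epimerise C8a.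

**Compound list**

1 | 4-methylidenecyclohexan-1-one | C=C1CCC(=O)CC1 | starting material
2 | (2S)-2-(methoxymethyl)-N-(4-methylidenecyclohexylidene)pyrrolidin-1-amine | COC[C@@H]1CCCN1N=C1CCC(=C)CC1 | intermediate
3 | lithium azaenolate of 2 (not isolated) | COC[C@@H]1CCCN1[N-]C1=CCC(=C)CC1.[Li+] | intermediate
4 | (2S)-2-(methoxymethyl)-N-[(2R)-2-methyl-4-methylidenecyclohexylidene]pyrrolidin-1-amine | COC[C@@H]1CCCN1N=C1CCC(=C)C[C@H]1C | intermediate
5 | (2R)-2-methyl-4-methylidenecyclohexan-1-one | C[C@@H]1CC(=C)CCC1=O | intermediate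
6 | lithium (6R)-6-methyl-4-methylidenecyclohex-1-en-1-olate (not isolated) | C[C@@H]1CC(=C)CC=C1[O-].[Li+] | intermediate
7 | (6R)-6-methyl-4-methylidenecyclohex-1-en-1-yl trifluoromethanesulfonate | C[C@@H]1CC(=C)CC=C1OS(=O)(=O)C(F)(F)F | intermediate
8 | 2-[(6R)-6-methyl-4-methylidenecyclohex-1-en-1-yl]acetonitrile | C[C@@H]1CC(=C)CC=C1CC#N | intermediate
9 | (2R)-2-methylbutanoic acid | CC[C@@H](C)C(=O)O | starting material
10 | (2R)-2-methylbutan-1-ol | CC[C@@H](C)CO | intermediate
11 | (2R)-2-methylbutanal | CC[C@@H](C)C=O | intermediate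
12 | α-lithio derivative of 8 (not isolated) | C[C@@H]1CC(=C)CC=C1[CH-]C#N.[Li+] | intermediate
13 | (4R)-3-hydroxy-4-methyl-2-[(6R)-6-methyl-4-methylidenecyclohex-1-en-1-yl]hexanenitrile (C2/C3 epimers) | CC[C@@H](C)C(O)C(C#N)C1=CCC(=C)C[C@H]1C | intermediate
14 | methanesulfonate of 13 (not isolated) | CC[C@@H](C)C(OS(C)(=O)=O)C(C#N)C1=CCC(=C)C[C@H]1C | intermediate
15 | (2Z,4R)-4-methyl-2-[(6R)-6-methyl-4-methylidenecyclohex-1-en-1-yl]hex-2-enenitrile | CC[C@@H](C)/C=C(\C#N)C1=CCC(=C)C[C@H]1C | intermediate
16 | (2R)-2-hydroxypropanoic acid (D-lactic acid) | C[C@@H](O)C(=O)O | starting material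
17 | (2R,5R)-2-tert-butyl-5-methyl-1,3-dioxolan-4-one | C[C@H]1O[C@@H](C(C)(C)C)OC1=O | intermediate
18 | lithium (2R)-2-tert-butyl-5-methyl-1,3-dioxol-4-olate (not isolated) | CC1=C([O-])O[C@H](C(C)(C)C)O1.[Li+] | intermediate
19 | lithiated open-chain Michael adduct of 15 and 18 (not isolated) | CC[C@@H](C)[C@H]([C-](C#N)C1=CCC(=C)C[C@H]1C)[C@]1(C)O[C@@H](C(C)(C)C)OC1=O.[Li+] | intermediate
20 | lithium hemiketal alkoxide from ring closure of 19 (not isolated) | CC[C@@H](C)[C@@H]1C(C#N)=C2[C@H](C)CC(=C)CC2C2([O-])O[C@H](C(C)(C)C)O[C@@]12C.[Li+] | intermediate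
21 | (2S,3R,5R)-3-[(2R)-butan-2-yl]-2-hydroxy-2,5-dimethyl-7-methylidene-1-oxo-1,2,3,4,5,6,7,8-octahydronaphthalene-4-carbonitrile (C4 epimers) | CC[C@@H](C)[C@@H]1C(C#N)C2=C(CC(=C)C[C@H]2C)C(=O)[C@@]1(C)O | intermediate
22 | (2S,3R,5R)-3-[(2R)-butan-2-yl]-1,2-dihydroxy-2,5-dimethyl-7-methylidene-1,2,3,4,5,6,7,8-octahydronaphthalene-4-carbonitrile (C1/C4 epimers) | CC[C@@H](C)[C@@H]1C(C#N)C2=C(CC(=C)C[C@H]2C)C(O)[C@@]1(C)O | intermediate
23 | trilithium salt of 22 (not isolated) | CC[C@@H](C)[C@@H]1[C-](C#N)C2=C(CC(=C)C[C@H]2C)C([O-])[C@@]1(C)[O-].[Li+].[Li+].[Li+] | intermediate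
24 | (2S,3R,4S,5R)-3-[(2R)-butan-2-yl]-1,2-dihydroxy-2,4,5-trimethyl-7-methylidene-1,2,3,4,5,6,7,8-octahydronaphthalene-4-carbonitrile (C1 epimers) | CC[C@@H](C)[C@@H]1[C@](C)(C#N)C2=C(CC(=C)C[C@H]2C)C(O)[C@@]1(C)O | intermediate
25 | lithium ketimide dialkoxide from 24 and MeLi (not isolated) | CC[C@@H](C)[C@@H]1[C@](C)(C(C)=[N-])C2=C(CC(=C)C[C@H]2C)C([O-])[C@@]1(C)[O-].[Li+].[Li+].[Li+] | intermediate
26 | (2S,3R,4S,5R)-4-acetyl-3-[(2R)-butan-2-yl]-2,4,5-trimethyl-7-methylidene-1,2,3,4,5,6,7,8-octahydronaphthalene-1,2-diol (C1 epimers) | CC[C@@H](C)[C@@H]1[C@](C)(C(C)=O)C2=C(CC(=C)C[C@H]2C)C(O)[C@@]1(C)O | intermediate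
27 | (2S,3R,4S,5R)-4-acetyl-3-[(2R)-butan-2-yl]-2-hydroxy-2,4,5-trimethyl-7-methylidene-3,4,5,6,7,8-hexahydronaphthalen-1(2H)-one | CC[C@@H](C)[C@@H]1[C@](C)(C(C)=O)C2=C(CC(=C)C[C@H]2C)C(=O)[C@@]1(C)O | intermediate
28 | dilithium enolate alkoxide of 27 (not isolated) | CC[C@@H](C)[C@@H]1[C@](C)(C([O-])=C)C2=C(CC(=C)C[C@H]2C)C(=O)[C@@]1(C)[O-].[Li+].[Li+] | intermediate
29 | (2S,3R,4S,5R)-3-[(2R)-butan-2-yl]-2-hydroxy-4-(3-hydroxypropanoyl)-2,4,5-trimethyl-7-methylidene-3,4,5,6,7,8-hexahydronaphthalen-1(2H)-one | CC[C@@H](C)[C@@H]1[C@](C)(C(=O)CCO)C2=C(CC(=C)C[C@H]2C)C(=O)[C@@]1(C)O | intermediate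
30 | (2S,3R,4S,5R,7R)-3-[(2R)-butan-2-yl]-2,7-dihydroxy-7-(hydroxymethyl)-4-(3-hydroxypropanoyl)-2,4,5-trimethyl-3,4,5,6,7,8-hexahydronaphthalen-1(2H)-one | CC[C@@H](C)[C@@H]1[C@](C)(C(=O)CCO)C2=C(C[C@@](O)(CO)C[C@H]2C)C(=O)[C@@]1(C)O | intermediate
31 | (2S,3R,4R,4aR,5R,7R,8aS)-3-[(2R)-butan-2-yl]-2,7-dihydroxy-7-(hydroxymethyl)-4-(3-hydroxypropanoyl)-2,4,5-trimethyloctahydronaphthalen-1(2H)-one | CC[C@@H](C)[C@@H]1[C@](C)(C(=O)CCO)[C@@H]2[C@H](C)C[C@](O)(CO)C[C@@H]2C(=O)[C@@]1(C)O | target

**Step count and risks**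

Total step count: 18. Longest linear sequence: 15 steps (steps 1–5, 8, 9, 11–18).

The three steps most likely to fail are these.

First, step 11, the proposed method. What may go wrong is proton transfer from the γ-position of 15 to the basic enolate instead of conjugate addition, poor facial selectivity at C3 in the conjugate addition, or failure of the hindered anion to acylate at C8a. The fallback makes the two bonds one after the other by known reactions, from 15 and 17 back to 21. Compound 17 is converted into its trimethylsilyl ketene acetal F1 (LiN(iPr)2, Me3SiCl). F1 should add to 15 in a TiCl4-promoted Mukaiyama–Michael reaction to give, after aqueous work-up, the open-chain adduct F2. Mild hydrolysis of the dioxolanone (LiOH, aq. THF) should give the hydroxy acid F3. Trifluoroacetic anhydride should then close the C1–C8a bond by intramolecular Friedel–Crafts-type acylation of the cyclohexene; K2CO3 in methanol removes the trifluoroacetate and equilibrates the alkene, arriving at 21.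

Second, step 18. What may go wrong is incomplete reduction of the hindered tetrasubstituted alkene, or delivery of hydrogen to the α-face through the two primary hydroxyls, which would give the wrong ring fusion. The fallback runs from 30 back to 31. The primary hydroxyls are silylated selectively (Et3SiCl, imidazole) to give the bis(triethylsilyl) ether F4, so that only the β-oriented tertiary hydroxyls at C2 and C7 can bind the catalyst. Hydrogenation under pressure (the same iridium complex, or Rh on Al2O3 if the cationic catalyst is poisoned) should give F5, and HF·pyridine should release 31.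

Third, step 16. What may go wrong is proton exchange after the first aldol addition, leading to double hydroxymethylation, or retro-aldol cleavage and dehydration of the β-hydroxy ketone during the quench. The fallback builds the chain without an enolate, from 24 back to 29. Reduction of the nitrile with iBu2AlH should give the aldehyde F6, and vinylmagnesium bromide the allylic alcohol F7. Oxidation of both secondary alcohols with (nPr4N)RuO4 and NMO should give the dienone F8. Copper-catalysed conjugate borylation of the unhindered vinyl ketone (CuCl, NaOtBu, B2pin2, MeOH) should give the boronate F9, which NaBO3 should oxidise to 29.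

Further compounds

F1 | step 11 | (2R)-2-tert-butyl-5-methyl-4-(trimethylsilyloxy)-1,3-dioxole | CC1=C(O[Si](C)(C)C)O[C@H](C(C)(C)C)O1
F2 | step 11 | (2R,5S)-2-tert-butyl-5-{(1R)-1-[(2R)-butan-2-yl]-2-cyano-2-[(6R)-6-methyl-4-methylidenecyclohex-1-en-1-yl]ethyl}-5-methyl-1,3-dioxolan-4-one | CC[C@@H](C)[C@H](C(C#N)C1=CCC(=C)C[C@H]1C)[C@]1(C)O[C@@H](C(C)(C)C)OC1=O
F3 | step 11 | (2S,3R)-3-[(2R)-butan-2-yl]-4-cyano-2-hydroxy-2-methyl-4-[(6R)-6-methyl-4-methylidenecyclohex-1-en-1-yl]butanoic acid | CC[C@@H](C)[C@H](C(C#N)C1=CCC(=C)C[C@H]1C)[C@](C)(O)C(=O)O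
F4 | step 18 | bis(triethylsilyl) ether of 30 at the two primary hydroxyls | CC[C@@H](C)[C@@H]1[C@](C)(C(=O)CCO[Si](CC)(CC)CC)C2=C(C[C@@](O)(CO[Si](CC)(CC)CC)C[C@H]2C)C(=O)[C@@]1(C)O
F5 | step 18 | bis(triethylsilyl) ether of 31 at the two primary hydroxyls | CC[C@@H](C)[C@@H]1[C@](C)(C(=O)CCO[Si](CC)(CC)CC)[C@@H]2[C@H](C)C[C@](O)(CO[Si](CC)(CC)CC)C[C@@H]2C(=O)[C@@]1(C)O
F6 | step 16 | (2S,3R,4S,5R)-3-[(2R)-butan-2-yl]-1,2-dihydroxy-2,4,5-trimethyl-7-methylidene-1,2,3,4,5,6,7,8-octahydronaphthalene-4-carbaldehyde (C1 epimers) | CC[C@@H](C)[C@@H]1[C@](C)(C=O)C2=C(CC(=C)C[C@H]2C)C(O)[C@@]1(C)O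
F7 | step 16 | (2S,3R,4S,5R)-3-[(2R)-butan-2-yl]-4-(1-hydroxyprop-2-en-1-yl)-2,4,5-trimethyl-7-methylidene-1,2,3,4,5,6,7,8-octahydronaphthalene-1,2-diol (carbinol epimers) | CC[C@@H](C)[C@@H]1[C@](C)(C(O)C=C)C2=C(CC(=C)C[C@H]2C)C(O)[C@@]1(C)O
F8 | step 16 | (2S,3R,4S,5R)-3-[(2R)-butan-2-yl]-2-hydroxy-2,4,5-trimethyl-7-methylidene-4-(prop-2-enoyl)-3,4,5,6,7,8-hexahydronaphthalen-1(2H)-one | CC[C@@H](C)[C@@H]1[C@](C)(C(=O)C=C)C2=C(CC(=C)C[C@H]2C)C(=O)[C@@]1(C)O
F9 | step 16 | (2S,3R,4S,5R)-3-[(2R)-butan-2-yl]-2-hydroxy-2,4,5-trimethyl-7-methylidene-4-[3-(4,4,5,5-tetramethyl-1,3,2-dioxaborolan-2-yl)propanoyl]-3,4,5,6,7,8-hexahydronaphthalen-1(2H)-one | CC[C@@H](C)[C@@H]1[C@](C)(C(=O)CCB3OC(C)(C)C(C)(C)O3)C2=C(CC(=C)C[C@H]2C)C(=O)[C@@]1(C)O
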